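## Retrosynthetic overview
- The acetates go on last. The tetrahydrofuran is the last ring formed, by 5-exo opening of a cis-5,6-epoxide by the C12 hydroxyl (C6–O bond, inversion at C6).
- C7–C8 comes from an anti-selective aldol between the α'-enolate of a 2-chloro-4-siloxycyclopentenone and a cis-α,β-epoxy aldehyde (C1–C7).
- The chlorocyclopentenone comes from a 2,2-dichlorocyclopentanone. This is made by one-carbon ring expansion (CH2N2, 1,2-shift of C12) of an α,α-dichlorocyclobutanone; the CCl2 group directs the shift and later becomes the vinyl chloride.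
- The four-membered ring is bought. C12 is set by a Pd-catalysed enantioselective allylation of the enediol bis-silyl ether, and the Z-octenyl chain by Z-selective cross-metathesis with hept-1-ene.
- The epoxy aldehyde comes from hex-5-enoic acid and (Z)-but-2-ene-1,4-diol by Z-selective cross-metathesis, Sharpless epoxidation and oxidation.

Assumption: the two Me3Si groups of commercial 1 count as protecting groups (C4O2 core, six non-H atoms); labels C1–C20 follow prostanoid numbering (C1 ester carbon, C9 ketone, C12 quaternary carbinol carbon).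

## Route

Step 1
Reactants: 1 1,2-bis(trimethylsilyloxy)cyclobut-1-ene; 2 allyl methyl carbonate
Product: 3 (R)-2-allyl-2-(trimethylsilyloxy)cyclobutan-1-one
Conditions: Pd2(dba)3 (2.5 mol %), (S)-(CF3)3-t-Bu-PHOX (6 mol %), Bu4N[Ph3SiF2] (0.3 equiv), THF, 25 °C
Reagents that add atoms: none
Why: Proposed new method: fluoride, and then the methoxide freed from 2, cleaves one of the two equivalent O–SiMe3 groups to release an α-siloxy cyclobutanone enolate, which binds the (π-allyl)Pd–PHOX cation and is C-allylated at the siloxy-bearing carbon by inner-sphere reductive elimination, the oxazoline t-Bu quadrant discriminating the enolate faces so that quaternary C12 is set as R (the ligand antipode is available if the sense is reversed); the closest known reaction type is the Pd–PHOX enantioselective Tsuji–Trost allylation of silyl enol ethers, of α-oxygenated enolates and of cyclobutanone enolates, not yet shown on an enediol bis-silyl ether.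

Step 2
Reactants: 3 (R)-2-allyl-2-(trimethylsilyloxy)cyclobutan-1-one; 4 hept-1-ene
Product: 5 (R)-2-[(Z)-oct-2-en-1-yl]-2-(trimethylsilyloxy)cyclobutan-1-one
Conditions: cyclometalated (adamantyl-chelate, nitrato) Ru Z-selective catalyst (3 mol %), 4 (4 equiv), THF, 35 °C, static vacuum
Reagents that add atoms: none
Why: Z-selective olefin cross-metathesis, in which the chelated NHC forces an all-syn side-bound metallacyclobutane and gives the kinetic Z-alkene, while the ketone, the silyl ether and C12 are untouched.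

Step 3
Reactants: 5 (R)-2-[(Z)-oct-2-en-1-yl]-2-(trimethylsilyloxy)cyclobutan-1-one
Product: 7 (S)-2,2-dichloro-4-[(Z)-oct-2-en-1-yl]-4-(trimethylsilyloxy)cyclobutan-1-one, via (4S)-2-chloro-4-[(Z)-oct-2-en-1-yl]-4-(trimethylsilyloxy)cyclobutan-1-one (C2 epimers) 6 (not isolated)
Conditions: LiHMDS (1.1 equiv), THF, −78 °C, then NCS (1.1 equiv); repeat once in the same flask; sat. NH4Cl
Reagents that add atoms: N-chlorosuccinimide O=C1CCC(=O)N1Cl
Why: Two successive enolate chlorinations, regiospecific because C10 is the only enolisable carbon (C12 is quaternary) and 6 is more acidic than 5, with a non-nucleophilic base at −78 °C avoiding semibenzilic ring contraction; C12 keeps its geometry and only the CIP descriptor changes.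

Step 4
Reactants: 7 (S)-2,2-dichloro-4-[(Z)-oct-2-en-1-yl]-4-(trimethylsilyloxy)cyclobutan-1-one
Product: 8 (R)-2,2-dichloro-4-[(Z)-oct-2-en-1-yl]-4-(trimethylsilyloxy)cyclopentan-1-one
Conditions: CH2N2 (3 equiv), Et2O–MeOH (20:1), 0 °C to rt
Reagents that add atoms: diazomethane C=[N+]=[N-]
Why: Büchner–Curtius–Schlotterbeck-type ring expansion, in which CH2N2 adds to the strained, chlorine-activated carbonyl and, since the electron-poor CCl2 carbon cannot migrate, the siloxy-bearing C12 makes the 1,2-shift onto the new C8 with loss of N2 and retention at C12; the less electrophilic cyclopentanone is not homologated again.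

Step 5
Reactants: 8 (R)-2,2-dichloro-4-[(Z)-oct-2-en-1-yl]-4-(trimethylsilyloxy)cyclopentan-1-one
Product: 10 (R)-2-chloro-4-[(Z)-oct-2-en-1-yl]-4-(trimethylsilyloxy)cyclopent-2-en-1-one, via (R)-2-chloro-4-[(Z)-oct-2-en-1-yl]-1,4-bis(trimethylsilyloxy)cyclopent-1-ene 9 (not isolated)
Conditions: Zn dust, Me3SiCl, THF, 0 °C to rt; filter under Ar, swap to MeCN; Pd(OAc)2 (1.05 equiv), rt
Reagents that add atoms: none
Why: Reductive silylation (zinc enolate trapped on oxygen) fixes the enol ether at C9=C10(Cl), and Saegusa–Ito dehydrogenation (β-hydride elimination from C11) gives the α-chloroenone without base, so E1cB loss of the β-siloxy group through a C8 enolate is avoided.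

Step 6
Reactants: 11 hex-5-enoic acid
Product: 12 methyl hex-5-enoate
Conditions: MeOH, H2SO4 (cat.), reflux
Reagents that add atoms: methanol CO
Why: Fischer esterification driven by excess methanol; no stereocentre is involved.

Step 7
Reactants: 12 methyl hex-5-enoate; 13 (Z)-but-2-ene-1,4-diol
Product: 14 methyl (Z)-7-hydroxyhept-5-enoate
Conditions: Ru dithiolate (stereoretentive) metathesis catalyst (3 mol %), 13 (2 equiv), THF, 22 °C
Reagents that add atoms: none
Why: Stereoretentive Z-selective cross-metathesis, in which the Z geometry of the diol is carried through the syn-substituted metallacyclobutane into the Z-allylic alcohol; ester and free OH are tolerated.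

Step 8
Reactants: 14 methyl (Z)-7-hydroxyhept-5-enoate
Product: 15 methyl 4-[(2R,3S)-3-(hydroxymethyl)oxiran-2-yl]butanoate (cis-epoxide; 5R,6S)
Conditions: Ti(OiPr)4 (10 mol %), L-(+)-diethyl tartrate (12 mol %), t-BuOOH, 4 Å MS, CH2Cl2, −20 °C
Reagents that add atoms: tert-butyl hydroperoxide CC(C)(C)OO
Why: Sharpless asymmetric epoxidation, in which the L-(+)-tartrate/Ti complex delivers oxygen to the alkene face that gives the (2S,3R)-2,3-epoxy alcohol, setting C5 and C6, and syn addition to the Z-alkene gives the cis-epoxide.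

Step 9
Reactants: 15 methyl 4-[(2R,3S)-3-(hydroxymethyl)oxiran-2-yl]butanoate
Product: 16 methyl 4-[(2R,3R)-3-formyloxiran-2-yl]butanoate (cis; 5R,6R by CIP, geometry unchanged)
Conditions: TEMPO (10 mol %), PhI(OAc)2 (1.1 equiv), CH2Cl2, rt
Reagents that add atoms: none
Why: Oxoammonium (TEMPO) oxidation of the primary alcohol under neutral conditions, which stops at the aldehyde and does not epimerise the cis-epoxy aldehyde.

Step 10
Reactants: 10 (R)-2-chloro-4-[(Z)-oct-2-en-1-yl]-4-(trimethylsilyloxy)cyclopent-2-en-1-one; 16 methyl 4-[(2R,3R)-3-formyloxiran-2-yl]butanoate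
Product: 17 methyl (5R,6S,7S,8S,12R,14Z)-10-chloro-5,6-epoxy-7-hydroxy-9-oxo-12-(trimethylsilyloxy)prosta-10,14-dienoate
Conditions: LDA (1.05 equiv), THF, −78 °C, 30 min; 16, −78 °C, 20 min; AcOH quench at −78 °C
Reagents that add atoms: none
Why: Lithium aldol addition, in which C8 is the only enolisable site, the ring-locked E-enolate reacts through a Zimmerman–Traxler chair to give the 7,8-anti adduct, the aldehyde comes in on the face of the slim OSiMe3 group (anti to the octenyl chain, setting C8), and the polar Felkin–Anh preference of the cis-epoxy aldehyde for the erythro epoxy alcohol is matched (setting C7).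

Step 11
Reactants: 17 methyl (5R,6S,7S,8S,12R,14Z)-10-chloro-5,6-epoxy-7-hydroxy-9-oxo-12-(trimethylsilyloxy)prosta-10,14-dienoate
Product: 19 methyl (5R,6S,7S,8S,12R,14Z)-10-chloro-6,12-epoxy-5,7-dihydroxy-9-oxoprosta-10,14-dienoate, via methyl (5R,6S,7S,8S,12R,14Z)-10-chloro-5,6-epoxy-7,12-dihydroxy-9-oxoprosta-10,14-dienoate 18 (not isolated)
Conditions: camphorsulfonic acid (10 mol %), wet CH2Cl2, 0 °C to rt
Reagents that add atoms: none
Why: Acid-catalysed desilylation followed by 5-exo-tet epoxide opening by the tertiary C12 hydroxyl, an SN2 attack that inverts C6 and leaves C5 untouched (cis-epoxide gives the 5,6-threo array), the cis-fused bicycle forming only from the 8,12-cis aldol.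

Step 12
Reactants: 19 methyl (5R,6S,7S,8S,12R,14Z)-10-chloro-6,12-epoxy-5,7-dihydroxy-9-oxoprosta-10,14-dienoate
Product: 20 methyl (5R)-5-acetoxy-5-[(2S,3S,3aS,6aR)-3-acetoxy-5-chloro-6a-[(Z)-oct-2-en-1-yl]-4-oxo-3,3a,4,6a-tetrahydro-2H-cyclopenta[b]furan-2-yl]pentanoate (target)
Conditions: Ac2O (4 equiv), pyridine, DMAP (5 mol %), CH2Cl2, 0 °C
Reagents that add atoms: acetic anhydride CC(=O)OC(C)=O
Why: Nucleophile-catalysed O-acylation of both secondary alcohols with retention, kept cold and short so that the new β-acetoxy ketone does not undergo E1cB elimination.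

## Compound list
1 | 1,2-bis(trimethylsilyloxy)cyclobut-1-ene | C[Si](C)(C)OC1=C(O[Si](C)(C)C)CC1 | starting material
2 | allyl methyl carbonate | C=CCOC(=O)OC | starting material
3 | (R)-2-allyl-2-(trimethylsilyloxy)cyclobutan-1-one | C=CC[C@]1(O[Si](C)(C)C)CCC1=O | intermediate
4 | hept-1-ene | C=CCCCCC | starting material
5 | (R)-2-[(Z)-oct-2-en-1-yl]-2-(trimethylsilyloxy)cyclobutan-1-one | CCCCC/C=C\C[C@]1(O[Si](C)(C)C)CCC1=O | intermediate
6 | (4S)-2-chloro-4-[(Z)-oct-2-en-1-yl]-4-(trimethylsilyloxy)cyclobutan-1-one (C2 epimers) | CCCCC/C=C\C[C@]1(O[Si](C)(C)C)CC(Cl)C1=O | intermediate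
7 | (S)-2,2-dichloro-4-[(Z)-oct-2-en-1-yl]-4-(trimethylsilyloxy)cyclobutan-1-one | CCCCC/C=C\C[C@]1(O[Si](C)(C)C)CC(Cl)(Cl)C1=O | intermediate
8 | (R)-2,2-dichloro-4-[(Z)-oct-2-en-1-yl]-4-(trimethylsilyloxy)cyclopentan-1-one | CCCCC/C=C\C[C@]1(O[Si](C)(C)C)CC(Cl)(Cl)C(=O)C1 | intermediate
9 | (R)-2-chloro-4-[(Z)-oct-2-en-1-yl]-1,4-bis(trimethylsilyloxy)cyclopent-1-ene | CCCCC/C=C\C[C@]1(O[Si](C)(C)C)CC(Cl)=C(O[Si](C)(C)C)C1 | intermediate
10 | (R)-2-chloro-4-[(Z)-oct-2-en-1-yl]-4-(trimethylsilyloxy)cyclopent-2-en-1-one | CCCCC/C=C\C[C@]1(O[Si](C)(C)C)C=C(Cl)C(=O)C1 | intermediate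
11 | hex-5-enoic acid | C=CCCCC(=O)O | starting material
12 | methyl hex-5-enoate | C=CCCCC(=O)OC | intermediate
13 | (Z)-but-2-ene-1,4-diol | OC/C=C\CO | starting material
14 | methyl (Z)-7-hydroxyhept-5-enoate | OC/C=C\CCCC(=O)OC | intermediate
15 | methyl 4-[(2R,3S)-3-(hydroxymethyl)oxiran-2-yl]butanoate | OC[C@H]1[C@@H](CCCC(=O)OC)O1 | intermediate
16 | methyl 4-[(2R,3R)-3-formyloxiran-2-yl]butanoate | O=C[C@H]1[C@@H](CCCC(=O)OC)O1 | intermediate
17 | methyl (5R,6S,7S,8S,12R,14Z)-10-chloro-5,6-epoxy-7-hydroxy-9-oxo-12-(trimethylsilyloxy)prosta-10,14-dienoate | CCCCC/C=C\C[C@]1(O[Si](C)(C)C)C=C(Cl)C(=O)[C@H]1[C@H](O)[C@H]2[C@@H](CCCC(=O)OC)O2 | intermediate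
18 | methyl (5R,6S,7S,8S,12R,14Z)-10-chloro-5,6-epoxy-7,12-dihydroxy-9-oxoprosta-10,14-dienoate | CCCCC/C=C\C[C@]1(O)C=C(Cl)C(=O)[C@H]1[C@H](O)[C@H]2[C@@H](CCCC(=O)OC)O2 | intermediate
19 | methyl (5R,6S,7S,8S,12R,14Z)-10-chloro-6,12-epoxy-5,7-dihydroxy-9-oxoprosta-10,14-dienoate | CCCCC/C=C\C[C@]12C=C(Cl)C(=O)[C@H]1[C@H](O)[C@H]([C@@H](CCCC(=O)OC)O)O2 | intermediate
20 | methyl (5R)-5-acetoxy-5-[(2S,3S,3aS,6aR)-3-acetoxy-5-chloro-6a-[(Z)-oct-2-en-1-yl]-4-oxo-3,3a,4,6a-tetrahydro-2H-cyclopenta[b]furan-2-yl]pentanoate | CCCCC/C=C\C[C@]12C=C(Cl)C(=O)[C@H]1[C@H](OC(C)=O)[C@H]([C@@H](CCCC(=O)OC)OC(C)=O)O2 | target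

## Step count and risks
Total step count: 12. Longest linear sequence: 8 (steps 1–5 and 10–12); steps 6–9 form the convergent branch.

**Step 1 (the proposed new step).** The level and sense of induction are unknown, O-allylation is possible, and the second silyl ether may be lost.
Fallback (known chemistry): setting out from 1, one O–Si bond is cleaved with MeLi (1.0 equiv, THF, 0 °C). The resulting lithium enolate is alkylated with allyl bromide to racemic 2-allyl-2-(trimethylsilyloxy)cyclobutan-1-one F1. Preparative chromatography on a chiral stationary phase then gives the R enantiomer, which is 3, and the route is rejoined there.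

**Step 4 (ring expansion).** Both α-carbons carry electron-withdrawing groups, so the betaine may close to the spiro-epoxide instead of undergoing the shift.
Fallback: setting out from 7, the epoxide is made on purpose by Corey–Chaykovsky methylenation with dimethylsulfonium methylide (THF–DMSO, −10 °C). This gives 4,4-dichloro-6-[(Z)-oct-2-en-1-yl]-6-(trimethylsilyloxy)-1-oxaspiro[2.3]hexane (C12 as in 7, mixture at the spiro carbon) F2. LiI in THF opens the CH2 terminus, and the iodohydrin alkoxide undergoes the same semipinacol 1,2-shift of C12 with loss of iodide. The route is rejoined at 8.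

**Step 10 (aldol).** The face selectivity between OSiMe3 and the octenyl chain may be low, and retro-aldol or elimination can compete.
Fallback: setting out from 10, the silyl ether is removed (citric acid, MeOH, 0 °C) to give (R)-2-chloro-4-hydroxy-4-[(Z)-oct-2-en-1-yl]cyclopent-2-en-1-one F3. Its alkoxide–enolate dianion (LDA, 2.1 equiv, −78 °C) is treated with 16, so that the lithium alkoxide binds the aldehyde and delivers it to its own face. A cold AcOH quench gives 18 directly, which is cyclised as in step 11, and the route is rejoined at 18.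

## Further compounds
F1 | step 1 | racemic 2-allyl-2-(trimethylsilyloxy)cyclobutan-1-one | C=CCC1(O[Si](C)(C)C)CCC1=O
F2 | step 4 | 4,4-dichloro-6-[(Z)-oct-2-en-1-yl]-6-(trimethylsilyloxy)-1-oxaspiro[2.3]hexane (mixture at the spiro carbon) | CCCCC/C=C\C[C@]1(O[Si](C)(C)C)CC(Cl)(Cl)C12CO2
F3 | step 10 | (R)-2-chloro-4-hydroxy-4-[(Z)-oct-2-en-1-yl]cyclopent-2-en-1-one | CCCCC/C=C\C[C@]1(O)C=C(Cl)C(=O)C1
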